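Split what has left the starting material into two heaps, and ask what ratio they stand in.

| flask | starting material | reagent in the second phase | remark | time | volume of the second phase over the first |
|---|---|---|---|---|---|
| spring | 20 mM | 10 mM | run made earlier |  |  |
| autumn | 20 mM | 40 mM | run made earlier |  |  |
| flask | 20 mM | 20.0 mM |  | 8.0 h | 2.0 |

| run | time / h | product / % | starting material / % |
|---|---|---|---|
| spring | 0.667 | 3.8 | 61.7 |
| spring | 2.00 | 8.1 | 26.1 |
| spring | 4.00 | 11.0 | 10.6 |
| spring | 6.00 | 11.1 | 4.9 |
| spring | 8.00 | 12.8 | 5.4 |
| autumn | 1.50 | 24.7 | 23.4 |
| autumn | 3.00 | 33.8 | 7.0 |
| autumn | 5.00 | 34.7 | 2.3 |
| autumn | 6.00 | 35.8 | 4.4 |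
| autumn | 8.00 | 39.2 | 1.5 |

(standard deviation of a reading: 1 percentage point)

- the product standing at 8.0 h, as a percentage of the starting material charged
- part of the starting material charged that has reacted at 8.0 h

- in the second phase: reagent in the second phase; everything else is in the first
- charges count per volume of the first phase; a concentration in a rate is the amount of a species over the volume of its own phase; every rate counts per litre of the first phase
- the earlier runs were read with a standard deviation of 1 percentage point
- steps that have been proposed: starting material + reagent in the reaction phase -> product; starting material <-> dormant form; reagent in the reaction phase <-> reagent in the second phase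
- the earlier runs hold the two phases in the same ratio of volumes as the flask asked about
- what has gone from starting material into another species counts as reacted, even if it can come back

What do you read first? The dormant form has no column, but the balance gives it: what is neither starting material nor product.

Which ratio? Product over dormant form, per mM of reagent charged to the second phase. Call it the split, a selectivity factor per mM. At 8.00 h it reads 0.0156 mM⁻¹ in spring and 0.0165 mM⁻¹ in autumn, so the mean split is 0.0161 mM⁻¹.

Why should it carry over? Both steps leave from starting material, and one needs reagent in the reaction phase while the other doesn't. The readings agree, with charges of 10 mM and 40 mM.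

The weak spot? The charge stands in for [reagent in the reaction phase]. The runs hold the flask's ratio of volumes, and that is as far as I can vouch for it.

And the flask? Its ratio is 0.322. First round: suppose the starting material is gone, and product is 24.3 %.

But in spring it isn't gone. There, at 8.00 h, dormant form over starting material reads 15.1, with its scatter. Put the first answer back, and my estimate for the flask is 4.99 % still standing as starting material. Second round: product 23.1 %, reacted 95.0 %.

The forecast says 22.5 % and 96 %, holding that “slow drainage of the dormant form adds about 3–4%”. My product stands 0.60 percentage points higher, by another road.

The flask gives 23.0 % and 95.6 %, so the forecast held.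

    starting material + reagent in the reaction phase → product (k = 0.00490 M⁻¹ s⁻¹)
    starting material ⇌ dormant form (K = 14.0, k = 1.80 × 10⁻⁴ s⁻¹)
    reagent in the reaction phase ⇌ reagent in the second phase, rate k3*([reagent in the reaction phase] - [reagent in the second phase]/K3) per volume of the first phase (partition coefficient = 0.470, kL = 0.00290 s⁻¹)

At 8.00 h the flask holds 72.6 % as dormant form, and the relaxation half-life of that step alone, 0.998 h, is short against 8.0 h. Its own split is 0.0158 mM⁻¹, beside the 0.0161 mM⁻¹ carried in.

The split carried in was read at 8.00 h. For this flask read at 2.0 h, spring at 2.00 h gives 0.0123 mM⁻¹, lower than at 8.00 h. Product should then be 19.8 % of what has reacted. Computed: 16.1 % with 77.9 % reacted, a share of 20.7 %.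

The runs are calculated from invented constants; noise was put on by code.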